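**Plan**
1. Retrosynthesis: the four phenols are masked as benzyl ethers. The chain is cut between C2 (α to the ketone C1) and C3, which gives an aryl methyl ketone and a 7-arylheptan-1-ol. The alcohol is then cut between C9 and the catechol ring carbon.
2. Forward: the catechol ring is joined to C9 by B-alkyl Suzuki–Miyaura coupling. C2–C3 is made by iridium hydrogen-borrowing alkylation of the methyl ketone with the alcohol. One fourfold hydrogenolysis finishes the route. No ring is built, since both benzene rings are bought.
3. Enabling feature: C1=O sits between C2 and the 2,6-dioxygenated benzene ring, which has no α-H, has both ortho carbons substituted, and is twisted out of the carbonyl plane. C2 is therefore the only enolisable carbon, and C1 is shielded from hydride and enolate attack. C3 can thus be brought in at the alcohol oxidation level, and the aldehyde never has to be made or handled.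
4. Stereochemistry: there is none to set. The transient E-enone double bond is reduced in the same flask.

Key step: step 3

Assumption: the target has no stereocentre and no stereogenic double bond, so the request for a single enantiomer is met by the one achiral compound and no stereocontrolling step is planned.

**Step 1**
Reactants: 1 2',6'-dihydroxyacetophenone
Product: 2 1-[2,6-bis(benzyloxy)phenyl]ethan-1-one
Conditions: BnBr (2.5 equiv), K2CO3 (3 equiv), DMF, 80 °C
Reagents that add atoms: benzyl bromide, BrCc1ccccc1
Why: Double Williamson ether synthesis (SN2 of the phenoxides on benzyl bromide), in which the second hydroxyl is hydrogen-bonded to the ketone and less nucleophilic, hence the excess reagent, dipolar aprotic solvent and heating, while carbonate does not deprotonate the methyl ketone.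

**Step 2**
Reactants: 3 4-bromo-1,2-bis(benzyloxy)benzene, 4 hept-6-en-1-ol
Product: 6 7-[3,4-bis(benzyloxy)phenyl]heptan-1-ol, via alkylborane 5 (not isolated)
Conditions: 4 (1.3 equiv), 9-BBN-H (2.2 equiv per 4), THF, 0 °C to rt; then 3, PdCl2(dppf) (5 mol %), 3 M aq NaOH, THF, 65 °C
Reagents that add atoms: 9-borabicyclo[3.3.1]nonane, [H]B1C2CCCC1CCC2 (its atoms other than hydrogen stand in 5 only and are lost again before 6)
Why: 9-BBN-H adds anti-Markovnikov to the terminal alkene of 4 (the free OH only consumes a second equivalent as a borinate that aqueous base hydrolyses again), and the hydroxide-activated B-alkyl-9-BBN transfers its primary alkyl group to the arylpalladium bromide from 3 in a B-alkyl Suzuki–Miyaura coupling, where the wide-bite-angle dppf ligand favours reductive elimination over β-hydride elimination and the benzyl ethers are inert.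

**Step 3**
Reactants: 2 1-[2,6-bis(benzyloxy)phenyl]ethan-1-one (1.3 equiv), 6 7-[3,4-bis(benzyloxy)phenyl]heptan-1-ol
Product: 9 1-[2,6-bis(benzyloxy)phenyl]-9-[3,4-bis(benzyloxy)phenyl]nonan-1-one, via aldehyde 7 (not isolated), via enone 8 (not isolated)
Conditions: [Cp*IrCl2]2 (2 mol %), KOH (0.5 equiv), toluene, 110 °C, sealed tube, Ar
Reagents that add atoms: none
Why: Hydrogen-borrowing α-alkylation: the iridium alkoxide of 6 loses a β-hydride to give aldehyde 7 and an Ir–H species, KOH condenses the C2 enolate of 2 with 7 (aldol addition, then E1cB loss of water) to the E-enone 8, and the stored Ir–H hands the hydrogen back to C2=C3, so the C2–C3 bond arises from a methyl ketone and an alcohol. The closest known reaction type is the [Cp*IrCl2]2/KOH alkylation of aryl methyl ketones, ortho,ortho'-disubstituted ones included, with primary aliphatic alcohols. No ring is closed and no stereocentre is formed, and the geometry of 8 is erased by its reduction. The step needs mono-alkylation at C2, cross- instead of self-condensation of 7, and 1,4- instead of 1,2-reduction. The substrate secures this because C2 is the only enolisable carbon of 2, the two ortho benzyloxy groups twist the ring out of the C1=O plane and so shield C1 from hydride and enolate attack and leave no ortho C–H for cyclometalation, 7 exists only at catalyst-level concentration beside a large excess of the enolate of 2, and a slight excess of 2 lets 6 run out before the slower alkylation of the now secondary C2 of 9 can compete. Aryl benzyl ethers should be inert to KOH and Ir–H in toluene at this temperature.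

**Step 4**
Reactants: 9 1-[2,6-bis(benzyloxy)phenyl]-9-[3,4-bis(benzyloxy)phenyl]nonan-1-one
Product: 10 malabaricone C, 1-(2,6-dihydroxyphenyl)-9-(3,4-dihydroxyphenyl)nonan-1-one
Conditions: H2 (1 atm), 10 % Pd/C, EtOAc/EtOH, rt; filtration through Celite under Ar
Reagents that add atoms: none
Why: Catalytic hydrogenolysis of the four aryl benzyl ethers under neutral conditions should free the oxidation-prone catechol only at the very end, the doubly ortho-substituted C1 ketone (hydrogen-bonded to both hydroxyls once they are free) should resist reduction at 1 atm, and any enone 8 carried over from step 3 would be saturated to the same product.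

**Compound list**
1 | 2',6'-dihydroxyacetophenone, 1-(2,6-dihydroxyphenyl)ethan-1-one | CC(=O)c1c(O)cccc1O | starting material
2 | 1-[2,6-bis(benzyloxy)phenyl]ethan-1-one | CC(=O)c1c(OCc2ccccc2)cccc1OCc1ccccc1 | intermediate
3 | 4-bromo-1,2-bis(benzyloxy)benzene | Brc1ccc(OCc2ccccc2)c(OCc2ccccc2)c1 | starting material
4 | hept-6-en-1-ol | OCCCCCC=C | starting material
5 | 9-{7-[(9-borabicyclo[3.3.1]nonan-9-yl)oxy]heptyl}-9-borabicyclo[3.3.1]nonane (formed in the flask in step 2) | C(CCCCCCOB1C2CCCC1CCC2)B1C2CCCC1CCC2 | intermediate
6 | 7-[3,4-bis(benzyloxy)phenyl]heptan-1-ol | OCCCCCCCc1ccc(OCc2ccccc2)c(OCc2ccccc2)c1 | intermediate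
7 | 7-[3,4-bis(benzyloxy)phenyl]heptanal (formed in the flask in step 3) | O=CCCCCCCc1ccc(OCc2ccccc2)c(OCc2ccccc2)c1 | intermediate
8 | (E)-1-[2,6-bis(benzyloxy)phenyl]-9-[3,4-bis(benzyloxy)phenyl]non-2-en-1-one (formed in the flask in step 3) | O=C(/C=C/CCCCCCc1ccc(OCc2ccccc2)c(OCc2ccccc2)c1)c1c(OCc2ccccc2)cccc1OCc1ccccc1 | intermediate
9 | 1-[2,6-bis(benzyloxy)phenyl]-9-[3,4-bis(benzyloxy)phenyl]nonan-1-one | O=C(CCCCCCCCc1ccc(OCc2ccccc2)c(OCc2ccccc2)c1)c1c(OCc2ccccc2)cccc1OCc1ccccc1 | intermediate
10 | malabaricone C, 1-(2,6-dihydroxyphenyl)-9-(3,4-dihydroxyphenyl)nonan-1-one (achiral) | O=C(CCCCCCCCc1ccc(O)c(O)c1)c1c(O)cccc1O | target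

Total step count: 4.
Longest linear sequence: 3 (steps 2, 3, 4, or steps 1, 3, 4).

**Steps most likely to fail**

Step 3 is the riskiest.
- The transient aldehyde may condense with itself.
- C2 may be alkylated a second time.
- The borrowed hydrogen may escape as H2, so that the sequence stalls at the enone stage.
- The base may be consumed by dehydrogenative oxidation of the alcohol to the carboxylate.

The fallback replaces the catalytic cascade by a classical enolate SN2 alkylation. It sets out from 6 and 2 and comes back at 9. Alcohol 6 would be converted by an Appel reaction (I2, PPh3, imidazole, CH2Cl2, 0 °C) into 4-(7-iodoheptyl)-1,2-bis(benzyloxy)benzene F1. The lithium enolate of 2 (LDA, THF/DMPU, −78 °C to rt) would then be alkylated with F1 to give 9.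

Step 2 comes next.
- Oxidative addition into the electron-rich aryl bromide may be slow.
- The alkylborane may be lost by protodeboronation, or the alkylpalladium species by β-hydride elimination.
- The borinate formed from the free hydroxyl may disturb transmetalation.

The fallback brings in the chain as an sp carbon nucleophile instead of an sp3 boron reagent. It sets out from 3 and comes back at 6. Sonogashira coupling of 3 with commercial hept-6-yn-1-ol (PdCl2(PPh3)2, CuI, Et3N, 70 °C) should give 7-[3,4-bis(benzyloxy)phenyl]hept-6-yn-1-ol F2. Its triple bond would be saturated with diimide (TsNHNH2, NaOAc, aqueous DME, reflux) or with H2 over ethylenediamine-poisoned Pd/C. Both methods spare benzyl ethers and give 6.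

Step 4 is third.
- The C1 carbonyl may be over-reduced.
- The two hindered ortho ethers may be cleaved incompletely.
- The freed catechol may be oxidised by air during filtration.

The fallback is non-reductive. It sets out from 9 and comes back at 10. Lewis-acid debenzylation with BCl3 and pentamethylbenzene as benzyl cation scavenger (CH2Cl2, −78 °C, then methanol quench) would give 10 directly. No new compound is made on this way (F0).

**Further compounds**
F1 | step 3 | 4-(7-iodoheptyl)-1,2-bis(benzyloxy)benzene | ICCCCCCCc1ccc(OCc2ccccc2)c(OCc2ccccc2)c1
F2 | step 2 | 7-[3,4-bis(benzyloxy)phenyl]hept-6-yn-1-ol | OCCCCCC#Cc1ccc(OCc2ccccc2)c(OCc2ccccc2)c1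
F0 | step 4 | none | none
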